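## Retrosynthetic overview

1. Myriaporone 4 ⇐ last‑step OH‑directed epoxidation of the C5=C6 olefin ⇐ one‑pot removal of two TBS ethers and a C9 dimethyl ketal.
2. C13 ethyl ketone ⇐ tertiary amide + EtLi; C6–C7 bond ⇐ chelation‑controlled addition of a (Z)‑alkenyl Grignard (C1–C6, from Roche ester) to a C7 lactol.
3. C7–C13 chain with C8, C10, C11 set ⇐ bicyclic acylal‑lactone ⇐ Baeyer–Villiger ⇐ enantiotopos‑selective hydroboration of a meso 8‑oxabicyclo[3.2.1]octene (key symmetry‑breaking step).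
4. Meso oxabicycle ⇐ two exo hydroxymethylations of 8‑oxabicyclo[3.2.1]oct‑6‑en‑3‑one ⇐ dearomative [4+3] cycloaddition of furan with the oxyallyl cation from tetrabromoacetone.
5. Ring order: oxabicycle (step 1) → ring‑expanded to the 2,9‑dioxabicyclo[3.3.1]nonanone (step 8) → opened to the chain (step 15) → oxirane last (step 18).

Assumption: the target is taken exactly as the given SMILES. With chain numbering C1 (propenyl CH3) to C15 (ethyl CH3) it reads 2Z,4S,5S,6R,7S,8R,10S,11S, and C4 and C7 are cis on the oxirane. The epoxide must therefore come from a C5=C6 olefin with C4 and C7 cis (6‑methyl trans to C4). Target numbering is used throughout; C8′ and C10′ are the hydroxymethyl carbons.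

## Route

**Step 1**
Reactants: 1 furan; 2 1,1,3,3‑tetrabromoacetone
Product: 3 (1R,5S)‑8‑oxabicyclo[3.2.1]oct‑6‑en‑3‑one (meso)
Conditions: Zn/Ag couple, furan (3 equiv), THF, −10 °C→rt; then Zn–Cu, NH4Cl, MeOH
Reagents that add atoms: none (both reactants are numbered)
Why: Zn reduction of 2 gives a dibromo‑oxyallyl cation that adds across C2/C5 of furan in a dearomative [4+3] cycloaddition, and Zn–Cu removes both bromines; furan C2–C5 and O become C11, C12, C13, C7 and the C11 oxygen, and the acetone unit becomes C8–C10.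

**Step 2**
Reactants: 3
Product: 4 rac‑(1S,2S,5S)‑2‑(hydroxymethyl)‑8‑oxabicyclo[3.2.1]oct‑6‑en‑3‑one (CH2OH exo/axial, trans to the etheno bridge)
Conditions: LDA (1.1 equiv), THF, −78 °C; CH2O (g, cracked paraformaldehyde); AcOH/THF quench at −78 °C
Reagents that add atoms: formaldehyde, C=O
Why: Kinetic lithium‑enolate aldol; the electrophile enters from the exo face, anti to the etheno bridge, which gives the trans relationship between CH2OH and the C1–C7 bond that becomes C10/C11 anti.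

**Step 3**
Reactants: 4
Product: 5 (1S,2S,4R,5R)‑2,4‑bis(hydroxymethyl)‑8‑oxabicyclo[3.2.1]oct‑6‑en‑3‑one (meso, both CH2OH exo)
Conditions: LDA (2.2 equiv), THF, −78 °C; CH2O (g); cold buffered quench
Reagents that add atoms: formaldehyde, C=O
Why: The alkoxide/enolate dianion forms only toward C4 because the remaining C2–H is equatorial and misaligned for enolisation (so C2 is not epimerised), and the aldol again occurs on the exo face because the endo face is blocked by the etheno bridge.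

**Step 4**
Reactants: 5
Product: 6 (1S,2S,4R,5R)‑2,4‑bis{[(tert‑butyldimethylsilyl)oxy]methyl}‑8‑oxabicyclo[3.2.1]oct‑6‑en‑3‑one (meso)
Conditions: TBSCl, imidazole, DMF, 0 °C
Reagents that add atoms: TBSCl, CC(C)(C)[Si](C)(C)Cl
Why: Standard silylation of primary alcohols under mild, cold conditions that do not equilibrate the axial α‑centres.

**Step 5**
Reactants: 6
Product: 7 (1S,2S,4R,5R)‑2,4‑bis(TBSOCH2)‑3,3‑dimethoxy‑8‑oxabicyclo[3.2.1]oct‑6‑ene (meso)
Conditions: MeOTMS (3 equiv), TMSOTf (10 mol %), CH2Cl2, −78→−30 °C; pyridine quench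
Reagents that add atoms: methoxytrimethylsilane, CO[Si](C)(C)C
Why: Noyori aprotic ketalisation tolerates TBS ethers and runs cold enough to avoid enolisation; the ketal locks C8/C10 and prevents β‑elimination once C7 becomes an acetal or aldehyde.

**Step 6 (key step)**
Reactants: 7
Product: 8 (1S,2S,4R,5S,6R)‑2,4‑bis(TBSOCH2)‑3,3‑dimethoxy‑8‑oxabicyclo[3.2.1]octan‑6‑ol (exo alcohol)
Conditions: (+)‑Ipc2BH [from (−)‑α‑pinene], THF, −25→0 °C; then 3 M NaOH, 30 % H2O2
Reagents that add atoms: hydrogen peroxide, OO (the new oxygen; the borane supplies H)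
Why: Brown asymmetric hydroboration adds from the exo face and selects one of the two enantiotopic olefin carbons, so this one step breaks the mirror symmetry, fixes the absolute configuration of C8, C10 and C11, and marks C13 (oxygenated) against C12 (CH2); the sense is assigned by analogy with norbornene and cis‑alkenes, and the antipodal borane is equally available.

**Step 7**
Reactants: 8
Product: 9 (1S,2S,4R,5S)‑2,4‑bis(TBSOCH2)‑3,3‑dimethoxy‑8‑oxabicyclo[3.2.1]octan‑6‑one
Conditions: Dess–Martin periodinane, NaHCO3, CH2Cl2, 0 °C→rt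
Reagents that add atoms: none
Why: Buffered Dess–Martin oxidation of a secondary alcohol; no epimerisable centre is α to the new ketone except the bridgehead.

**Step 8**
Reactants: 9
Product: 10 (1R,5S,6S,8R)‑6,8‑bis(TBSOCH2)‑7,7‑dimethoxy‑2,9‑dioxabicyclo[3.3.1]nonan‑3‑one
Conditions: mCPBA, NaHCO3, CH2Cl2, 0 °C→rt
Reagents that add atoms: mCPBA, OOC(=O)c1cccc(Cl)c1
Why: Baeyer–Villiger oxidation in which the α‑oxygenated bridgehead carbon migrates with retention, leaving C13 as a lactone carbonyl and C7 as an acylal (masked aldehyde), so the two ends differ in oxidation level.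

**Step 9**
Reactants: 11 methyl (R)‑3‑hydroxy‑2‑methylpropanoate (Roche ester)
Product: 12 methyl (R)‑3‑[(tert‑butyldimethylsilyl)oxy]‑2‑methylpropanoate
Conditions: TBSCl, imidazole, CH2Cl2, rt
Reagents that add atoms: TBSCl, CC(C)(C)[Si](C)(C)Cl
Why: Routine silylation; the chiral‑pool centre becomes C4.

**Step 10**
Reactants: 12
Product: 13 (R)‑3‑[(tert‑butyldimethylsilyl)oxy]‑2‑methylpropanal
Conditions: DIBAL‑H (1.05 equiv), CH2Cl2, −78 °C; Rochelle salt
Reagents that add atoms: none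
Why: Partial ester reduction through the stable aluminium hemiacetal at −78 °C; the α‑centre is untouched.

**Step 11**
Reactants: 13
Product: 14 tert‑butyldimethyl{[(2S,3Z)‑2‑methylpent‑3‑en‑1‑yl]oxy}silane
Conditions: EtPPh3Br, KHMDS, THF, −78 °C→rt
Reagents that add atoms: ethyltriphenylphosphonium bromide, CC[P+](c1ccccc1)(c1ccccc1)c1ccccc1.[Br-]
Why: Salt‑free Wittig reaction of a non‑stabilised ylide gives the Z olefin (C2=C3).

**Step 12**
Reactants: 14
Product: 15 (2S,3Z)‑2‑methylpent‑3‑en‑1‑ol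
Conditions: TBAF, THF, 0 °C; careful concentration (volatile)
Reagents that add atoms: none
Why: Fluoride desilylation.

**Step 13**
Reactants: 15
Product: 16 (2S,3Z)‑2‑methylpent‑3‑enal
Conditions: Dess–Martin periodinane, NaHCO3, CH2Cl2, 0 °C; filtered cold solution used at once
Reagents that add atoms: none
Why: Neutral, buffered oxidation avoids epimerisation and conjugation of the β,γ‑unsaturated aldehyde.

**Step 14**
Reactants: 16
Product: 17 (2Z,4S,5Z)‑2‑iodo‑4‑methylhepta‑2,5‑diene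
Conditions: EtPPh3I, n‑BuLi, THF; I2, −78 °C; NaHMDS, −20 °C; then 16, −78 °C
Reagents that add atoms: ethyltriphenylphosphonium iodide, CC[P+](c1ccccc1)(c1ccccc1)c1ccccc1.[I-]; iodine, II
Why: Stork–Zhao‑type olefination with the α‑iodo ylide gives the (Z)‑2‑iodoalkene (I cis to C4), which is the geometry needed for C7 to end up cis to C4.

**Step 15**
Reactants: 10; 17
Product: 18 the C13 pyrrolidine amide, 7,11‑diol, 9,9‑dimethyl ketal, 8′,10′‑bis‑TBS ether (2Z,4S,5Z,7S,8R,10S,11S)
Conditions: pyrrolidine, i‑PrMgCl, THF, −20→0 °C; then the alkenyl Grignard from 17 (2 equiv; t‑BuLi, Et2O, −78 °C; MgBr2·OEt2), CH2Cl2/Et2O, −78→0 °C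
Reagents that add atoms: pyrrolidine, C1CCNC1
Why: Magnesium pyrrolidide opens the activated lactone (Bodroux aminolysis) to a Grignard‑inert tertiary amide and releases the magnesium lactolate; its open aldehyde is trapped by the alkenyl Grignard (I/Li exchange with retention) under Cram‑chelate control (Mg bridging C7=O and a C9 ketal oxygen, attack anti to the C8 CH2OTBS), giving the 7,8‑anti (7S) alcohol.

**Step 16**
Reactants: 18
Product: 19 the 5,6‑olefin precursor as its 9,9‑dimethyl ketal, 8′,10′‑bis‑TBS ether (ethyl ketone at C13)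
Conditions: EtLi (5 equiv), THF, −78→−20 °C; inverse quench into cold aq. NH4Cl
Reagents that add atoms: ethyllithium, [Li]CC
Why: Organolithium addition to a tertiary amide gives a tetrahedral alkoxide that is stable until quench (as in β‑alkoxide amide‑to‑ketone conversions), so the ketone is released only on work‑up; two equivalents are consumed by the hydroxyls.

**Step 17**
Reactants: 19
Product: 20 (5S,6S,8R,9S,10Z,12S,13Z)‑5,9‑dihydroxy‑6,8‑bis(hydroxymethyl)‑10,12‑dimethylpentadeca‑10,13‑diene‑3,7‑dione (5,6‑deoxy‑myriaporone 4)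
Conditions: aq. HF (48 %)/MeCN (5:95), 0 °C
Reagents that add atoms: water, O (oxygen of the C9 ketone)
Why: Dilute aqueous HF cleaves both primary TBS ethers and hydrolyses the strained dimethyl ketal in one base‑free operation, avoiding retro‑aldol and β‑elimination; no stereocentre is touched.

**Step 18**
Reactants: 20
Product: 21 myriaporone 4
Conditions: mCPBA (1.1 equiv), NaHCO3, CH2Cl2, −20 °C
Reagents that add atoms: mCPBA, OOC(=O)c1cccc(Cl)c1
Why: Hydroxyl‑directed (Henbest) epoxidation: A(1,3) strain between C4 and C7 holds H7 in the olefin plane and the 7‑OH delivers the peracid to its own face, giving the threo epoxy alcohol (5S,6R) by syn addition with C4 and C7 still cis; the hydroxyl‑activated trisubstituted olefin reacts well before the Z‑disubstituted C2=C3 olefin.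

## Compound list

1 | furan | c1ccoc1 | starting material
2 | 1,1,3,3‑tetrabromoacetone | O=C(C(Br)Br)C(Br)Br | starting material
3 | (1R,5S)‑8‑oxabicyclo[3.2.1]oct‑6‑en‑3‑one (meso) | C1=C[C@H]2CC(=O)C[C@@H]1O2 | intermediate
4 | rac‑(1S,2S,5S)‑2‑(hydroxymethyl)‑8‑oxabicyclo[3.2.1]oct‑6‑en‑3‑one (one enantiomer drawn) | C1=C[C@H]2[C@H](CO)C(=O)C[C@@H]1O2 | intermediate
5 | (1S,2S,4R,5R)‑2,4‑bis(hydroxymethyl)‑8‑oxabicyclo[3.2.1]oct‑6‑en‑3‑one (meso) | C1=C[C@H]2[C@H](CO)C(=O)[C@H](CO)[C@@H]1O2 | intermediate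
6 | bis‑TBS ether of 5 (meso) | C1=C[C@H]2[C@H](CO[Si](C)(C)C(C)(C)C)C(=O)[C@H](CO[Si](C)(C)C(C)(C)C)[C@@H]1O2 | intermediate
7 | (1S,2S,4R,5R)‑2,4‑bis(TBSOCH2)‑3,3‑dimethoxy‑8‑oxabicyclo[3.2.1]oct‑6‑ene (meso) | C1=C[C@H]2[C@H](CO[Si](C)(C)C(C)(C)C)C(OC)(OC)[C@H](CO[Si](C)(C)C(C)(C)C)[C@@H]1O2 | intermediate
8 | (1S,2S,4R,5S,6R)‑2,4‑bis(TBSOCH2)‑3,3‑dimethoxy‑8‑oxabicyclo[3.2.1]octan‑6‑ol | O[C@@H]1C[C@H]2[C@H](CO[Si](C)(C)C(C)(C)C)C(OC)(OC)[C@H](CO[Si](C)(C)C(C)(C)C)[C@@H]1O2 | intermediate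
9 | (1S,2S,4R,5S)‑2,4‑bis(TBSOCH2)‑3,3‑dimethoxy‑8‑oxabicyclo[3.2.1]octan‑6‑one | O=C1C[C@H]2[C@H](CO[Si](C)(C)C(C)(C)C)C(OC)(OC)[C@H](CO[Si](C)(C)C(C)(C)C)[C@@H]1O2 | intermediate
10 | (1R,5S,6S,8R)‑6,8‑bis(TBSOCH2)‑7,7‑dimethoxy‑2,9‑dioxabicyclo[3.3.1]nonan‑3‑one | O=C1C[C@H]2[C@H](CO[Si](C)(C)C(C)(C)C)C(OC)(OC)[C@H](CO[Si](C)(C)C(C)(C)C)[C@H](O2)O1 | intermediate
11 | methyl (R)‑3‑hydroxy‑2‑methylpropanoate | COC(=O)[C@H](C)CO | starting material
12 | methyl (R)‑3‑[(tert‑butyldimethylsilyl)oxy]‑2‑methylpropanoate | COC(=O)[C@H](C)CO[Si](C)(C)C(C)(C)C | intermediate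
13 | (R)‑3‑[(tert‑butyldimethylsilyl)oxy]‑2‑methylpropanal | O=C[C@H](C)CO[Si](C)(C)C(C)(C)C | intermediate
14 | tert‑butyldimethyl{[(2S,3Z)‑2‑methylpent‑3‑en‑1‑yl]oxy}silane | C/C=C\[C@H](C)CO[Si](C)(C)C(C)(C)C | intermediate
15 | (2S,3Z)‑2‑methylpent‑3‑en‑1‑ol | C/C=C\[C@H](C)CO | intermediate
16 | (2S,3Z)‑2‑methylpent‑3‑enal | C/C=C\[C@H](C)C=O | intermediate
17 | (2Z,4S,5Z)‑2‑iodo‑4‑methylhepta‑2,5‑diene | C/C=C\[C@H](C)/C=C(/C)I | intermediate
18 | C13 pyrrolidine amide, 7,11‑diol, 9,9‑dimethyl ketal, 8′,10′‑bis‑TBS ether (2Z,4S,5Z,7S,8R,10S,11S) | C/C=C\[C@H](C)/C=C(/C)[C@@H](O)[C@@H](CO[Si](C)(C)C(C)(C)C)C(OC)(OC)[C@@H](CO[Si](C)(C)C(C)(C)C)[C@@H](O)CC(=O)N1CCCC1 | intermediate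
19 | 5,6‑deoxy‑myriaporone 4, 9,9‑dimethyl ketal, 8′,10′‑bis‑TBS ether | C/C=C\[C@H](C)/C=C(/C)[C@@H](O)[C@@H](CO[Si](C)(C)C(C)(C)C)C(OC)(OC)[C@@H](CO[Si](C)(C)C(C)(C)C)[C@@H](O)CC(=O)CC | intermediate
20 | (5S,6S,8R,9S,10Z,12S,13Z)‑5,9‑dihydroxy‑6,8‑bis(hydroxymethyl)‑10,12‑dimethylpentadeca‑10,13‑diene‑3,7‑dione | C/C=C\[C@H](C)/C=C(/C)[C@@H](O)[C@@H](CO)C(=O)[C@@H](CO)[C@@H](O)CC(=O)CC | intermediate
21 | myriaporone 4 (open keto form) | C/C=C\[C@H](C)[C@@H]1O[C@]1(C)[C@@H](O)[C@@H](CO)C(=O)[C@@H](CO)[C@@H](O)CC(=O)CC | target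

## Step count and risks

Total steps: 18. Longest linear sequence: 12 (steps 1–8, then 15–18); the side‑chain branch is 6 steps (9–14).

Steps most likely to fail, each with a fallback that changes the approach:

1. **Step 3 (second exo hydroxymethylation, syn‑diaxial to the first).** Fallback: deliver the second carbon intramolecularly. Silylate 4 with BrCH2SiMe2Cl, form the C4 enolate so the tethered bromide alkylates the exo face, then Tamao oxidation (KF, KHCO3, H2O2) to reach 5.
2. **Step 5 (ketalisation of a ketone flanked by two axial substituents).** Fallback: carry C9 as an alcohol instead. Reduce 6, protect as the PMB ether, run the same hydroboration/Baeyer–Villiger/coupling sequence, then regenerate the ketone late (DDQ, then Dess–Martin with C7/C11‑OH temporarily as TES ethers).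
3. **Step 15 (lactol opening and C7 diastereoselectivity; Felkin addition would give the wrong epimer).** Fallback: set C7 by reduction instead of addition. Oxidise the lactol amide to the δ‑lactone (TEMPO/PhI(OAc)2), add the alkenyllithium to give the C7 enone, and reduce under reagent control (CBS).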